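In a one-step world you would read the yield off a single rate constant. This flask has solid E feeding Z into solution, and L that reacts with Z but also with itself.

E 24 mM; L 4.00 equiv; time 50 min

    E ⇌ Z, rate k1*(cs1 - [Z]) while solid is left; crystals form when [Z] > cs1 (cs1 = 2.6 mM, k1 = 0.0170 s⁻¹)
    Z + L → Z.L (k2 = 0.0966 M⁻¹ s⁻¹)
    D ⇌ Z.L, rate k3*(cs3 - [Z.L]) while solid is left; crystals form when [Z.L] > cs3 (cs3 = 9.4 mM, k3 = 0.00882 s⁻¹)
    2 L → L2 (k4 = 0.00943 M⁻¹ s⁻¹)

- what is said of Z.L includes D
- where a step has two of a species, its rate is k times that concentration squared, and two are used at each turn
- E, D is a solid; its amount is given per volume of the solution
- at the start none of E is in solution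
- run time (flask): 50 min

- how much Z.L and D together there is at 50 min, in percent of the E charged
- the change that raises the amount of Z.L and D together at 50 min, in percent of the E charged most ("none" if none brings more than 2 percentage points) (delta / gamma / epsilon / beta / none)
- amount of Z.L and D together at 50 min, in percent of the E charged, after epsilon

- delta: doubling the dissolution coefficient of step 1, all else as stated
- gamma: doubling the solubility in step 1, all else as stated
- epsilon: doubling the amount of L, all else as stated
- beta: doubling the dissolution coefficient of step 3, all else as stated

Work with the fraction of L left, not the fraction of product made. You charge 96.0 mM of L. By self-pairing alone, the fraction left after time t is one over (one plus t/τ), where τ is 9.21 min. After 50 min that reckoning leaves 15.5%, and I set aside the L that capture uses.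

Z is fed by dissolving and drained by capture. At the start, capture is pseudo-first-order in Z, with constant 0.00927 s⁻¹. That is slower than the dissolving coefficient 0.0170 s⁻¹. The two balance with Z at 64.7% of its solubility, and I hold that share fixed as a rough step.

Capture goes with L and self-pairing with its square, so L cancels per unit of ln(1/f). The yield gained per unit is the rate constant of capture times Z, over twice the rate constant of pairing, as a part of the E charged. That ratio is 35.9%: the capture number, the part of the charge captured each time the L left falls by a factor e.

So my y is 66.8%. Doubling L halves τ. I keep the capture number, as a guess, and get yb as 88.8%. Doubling the solubility doubles the capture number and gives 134%, more than the charge, so I cap that estimate at the charge. Faster dissolving, with the share of solubility reckoned anew, gives 81.1%. Beta moves material between Z.L and D, which are counted together. My choice is gamma.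

The forecast gives 71% (65% to 76%), 87% after epsilon (80% to 93%), and gamma, calling extra L “largely wasted on faster dimerisation”. My y is lower than its figure, and my yb is higher.

The flask gives 70.6%, and 87.3% after epsilon. The best change is gamma, worth 28 percentage points. In the flask Z stood at 73.4% of its solubility at 5.00 min. At 25.0 min the capture number gives 47.1%, and the flask held 49.7% as Z.L and D.

For the neighbour with 1.60 equiv of L, the same capture number gives 41.5%. That neighbour's run gives 45.8%.

The numbers are invented; the rest is arithmetic.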